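**Retrosynthetic overview**

1. Numbering as in germacranes: ring C1–C10 (C1=C10), CH2OH C15 on C4, angelate oxygen on C6, lactone C11(=C13)–C12(=O)–O–C8 fused at C7–C8, CH2OH C14 on C10; the target 30 is (4R,6R,7R,8R).
2. Endgame: 30 ⇐ desilylation, allylic oxidation of C12 (oxolane to lactone) and C6 angeloylation of the bicyclic 3-methylideneoxolane 24, which carries C12 one oxidation level lower.
3. Key disconnection: C9–C10 and O–C8 together, by a palladium-catalysed alkene carboetherification of the acyclic bromo-dienol 23; the oxolane ring (O, C12, C11, C7, C8) and the ten-membered carbocycle close in this one step and C8 is set; no ring exists before it.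
4. Enabling feature: the ring oxygen stands γ to the C8=C9 vinyl group through C12–C11–C7 (a γ-hydroxy terminal alkene), and C9 is a methylene between oxygenated C8 and the trisubstituted alkene carbon C10, whose C9 and C2 are cis on the ring, so C10 can enter as a (Z)-alkenyl bromide.
5. 23 ⇐ Evans syn-aldol (C6, C7) of aldehyde 14 with crotonyl imide 15, then thioester → allylsilane → allylic alcohol; 14 ⇐ Evans allylation (C4) of the hex-5-ynoyl imide, hydroxymethylation, trans-hydrostannation and bromodestannylation (alkene geometry).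

Key step: step 15

Abbreviations: TBDPS = tert-butyldiphenylsilyl; TES = triethylsilyl. Atom numbers C1–C15 in the text are the germacrane numbers of line 1.

**Route**

Step 1
Reactants: 1 hex-5-ynoic acid; 2 (4S)-4-benzyl-1,3-oxazolidin-2-one
Product: 4 (4S)-4-benzyl-3-(hex-5-ynoyl)-1,3-oxazolidin-2-one, via hex-5-ynoic pivalic anhydride 3 (not isolated)
Conditions: PivCl, Et3N, THF, −20 °C; then 2, LiCl, −20 °C to rt
Reagents that add atoms: none
Why: Mixed-anhydride N-acylation of the LiCl-activated oxazolidinone is the standard mild entry to Evans imides and leaves the terminal alkyne untouched.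

Step 2
Reactants: 4
Product: 6 (4S)-4-benzyl-3-[(2R)-2-(prop-2-en-1-yl)hex-5-ynoyl]-1,3-oxazolidin-2-one, via sodium imide enolate 5 (not isolated)
Conditions: NaN(SiMe3)2, THF, −78 °C; allyl iodide, −78 to −45 °C
Reagents that add atoms: allyl iodide, C=CCI
Why: Evans asymmetric alkylation: the chelated sodium (Z)-enolate is allylated on the face opposite the benzyl group, which sets C4 (R) with C5 and C6 coming from the allyl group.

Step 3
Reactants: 6
Product: 7 (2R)-2-(prop-2-en-1-yl)hex-5-yn-1-ol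
Conditions: LiBH4, MeOH (1 equiv), Et2O, 0 °C
Reagents that add atoms: none
Why: Reductive cleavage of the imide with LiBH4 gives the primary alcohol (C15) and releases the auxiliary without touching alkyne, alkene or the α-stereocentre.

Step 4
Reactants: 7
Product: 9 (2R)-2-(prop-2-en-1-yl)hept-5-yne-1,7-diol, via dilithium alkoxide acetylide 8 (not isolated)
Conditions: n-BuLi (2.2 equiv), THF, −78 to 0 °C; (CH2O)n, 0 °C to rt; H2O
Reagents that add atoms: paraformaldehyde (reacts as formaldehyde), C=O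
Why: Acetylide hydroxymethylation: the alkoxide–acetylide dianion adds to formaldehyde at carbon and installs C14 as a propargylic alcohol.

Step 5
Reactants: 9
Product: 10 (2Z,6R)-6-(prop-2-en-1-yl)-2-(tributylstannyl)hept-2-ene-1,7-diol
Conditions: [Cp*RuCl]4 (2 mol %), Bu3SnH (1.1 equiv, slow addition), CH2Cl2, rt
Reagents that add atoms: tributyltin hydride, CCCC[SnH](CCCC)CCCC
Why: Ruthenium-catalysed trans-hydrostannation of a propargylic alcohol: the free hydroxyl steers tin to the proximal alkyne carbon (C10) and hydrogen is delivered anti, so tin and C2 end up cis, and the terminal alkene does not react.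

Step 6
Reactants: 10
Product: 11 bis-TBDPS ether of 10, (2Z,6R)-1,7-bis(TBDPS-oxy)-6-(prop-2-en-1-yl)-2-(tributylstannyl)hept-2-ene
Conditions: TBDPSCl (2.4 equiv), imidazole, DMF, rt
Reagents that add atoms: tert-butyl(chloro)diphenylsilane, CC(C)(C)[Si](Cl)(c1ccccc1)c1ccccc1
Why: Imidazole-mediated silylation protects both primary alcohols (C14–OH, C15–OH) under non-acidic conditions that the alkenylstannane tolerates.

Step 7
Reactants: 11
Product: 12 (2Z,6R)-2-bromo-1,7-bis(TBDPS-oxy)-6-(prop-2-en-1-yl)hept-2-ene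
Conditions: N-bromosuccinimide, CH2Cl2, −78 to 0 °C
Reagents that add atoms: N-bromosuccinimide, BrN1C(=O)CCC1=O
Why: Bromodestannylation is an ipso-substitution at the alkenyl carbon with retention, so the (Z)-bromide (Br and C2 cis) results, and with both hydroxyls silylated the isolated terminal alkene has no internal nucleophile for bromoetherification.

Step 8
Reactants: 12
Product: 14 (3R,6Z)-7-bromo-8-(TBDPS-oxy)-3-[(TBDPS-oxy)methyl]oct-6-enal, via vicinal diol 13 (not isolated)
Conditions: OsO4 (2 mol %), NaIO4 (4 equiv), 2,6-lutidine, dioxane/H2O (3:1), rt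
Reagents that add atoms: OsO4, O=[Os](=O)(=O)=O; NaIO4 (terminal oxidant), [Na+].[O-]I(=O)(=O)=O
Why: Lemieux–Johnson oxidation: OsO4 dihydroxylates the monosubstituted alkene far faster than the deactivated bromoalkene and periodate cleaves the diol to the C6 aldehyde.

Step 9
Reactants: 2
Product: 15 (4S)-4-benzyl-3-[(2E)-but-2-enoyl]-1,3-oxazolidin-2-one
Conditions: (E)-crotonic anhydride, Et3N, LiCl, THF, rt
Reagents that add atoms: (E)-crotonic anhydride, C/C=C/C(=O)OC(=O)/C=C/C
Why: N-Acylation of the oxazolidinone with the anhydride under LiCl/Et3N activation gives the conjugated crotonyl imide without passing through a strongly basic amide anion.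

Step 10
Reactants: 14; 15
Product: 17 (4S)-4-benzyl-3-[(2S,3R,5R,8Z)-9-bromo-10-(TBDPS-oxy)-5-[(TBDPS-oxy)methyl]-2-ethenyl-3-hydroxydec-8-enoyl]-1,3-oxazolidin-2-one, via dibutylboron dienolate 16 (not isolated)
Conditions: Bu2BOTf, Et3N, CH2Cl2, −78 to 0 °C; 14, −78 to 0 °C; then pH 7 buffer, MeOH, H2O2, 0 °C
Reagents that add atoms: none
Why: Evans syn-aldol: the boron dienolate of the crotonyl imide reacts at its α-carbon through a Zimmerman–Traxler chair, and the auxiliary fixes C6 (R) and C7 with O6 and the vinyl group syn, as the target requires.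

Step 11
Reactants: 17
Product: 18 TES ether of 17, (4S)-4-benzyl-3-[(2S,3R,5R,8Z)-9-bromo-10-(TBDPS-oxy)-5-[(TBDPS-oxy)methyl]-2-ethenyl-3-(TES-oxy)dec-8-enoyl]-1,3-oxazolidin-2-one
Conditions: Et3SiOTf, 2,6-lutidine, CH2Cl2, −78 °C
Reagents that add atoms: triethylsilyl trifluoromethanesulfonate, CC[Si](CC)(CC)OS(=O)(=O)C(F)(F)F
Why: Silylation of the C6 hydroxyl with the silyl triflate and a hindered base blocks retro-aldol and gives a group that can later be removed in the presence of the primary TBDPS ethers.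

Step 12
Reactants: 18
Product: 19 S-ethyl (2S,3R,5R,8Z)-9-bromo-10-(TBDPS-oxy)-5-[(TBDPS-oxy)methyl]-2-ethenyl-3-(TES-oxy)dec-8-enethioate
Conditions: EtSH, n-BuLi, THF, 0 °C
Reagents that add atoms: ethanethiol, CCS
Why: Transthioesterification with lithium ethanethiolate attacks the exocyclic imide carbonyl and, being only weakly basic, should leave the α-vinyl stereocentre C7 and the β-silyloxy group untouched.

Step 13
Reactants: 19
Product: 21 [(3R,4R,6R,9Z)-10-bromo-11-(TBDPS-oxy)-6-[(TBDPS-oxy)methyl]-3-ethenyl-2-methylidene-4-(TES-oxy)undec-9-en-1-yl]trimethylsilane, via bis(trimethylsilylmethyl) carbinol 20 (not isolated)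
Conditions: CeCl3, Me3SiCH2MgCl (5 equiv), THF, −78 °C to rt; then SiO2, CH2Cl2, rt
Reagents that add atoms: (trimethylsilyl)methylmagnesium chloride, C[Si](C)(C)C[Mg]Cl
Why: Cerium-mediated double addition of the non-basic (trimethylsilyl)methyl reagent to the thioester and Peterson olefination of the carbinol on silica gel should give the 2-substituted allylsilane (C11 with C12 and C13) without enolising C7.

Step 14
Reactants: 21
Product: 23 (3R,4R,6R,9Z)-10-bromo-11-(TBDPS-oxy)-6-[(TBDPS-oxy)methyl]-3-ethenyl-2-methylidene-4-(TES-oxy)undec-9-en-1-ol, via epoxysilane 22 (not isolated)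
Conditions: mCPBA (1.05 equiv), CH2Cl2, −20 to 0 °C; aq. NaHCO3
Reagents that add atoms: 3-chloroperoxybenzoic acid, OOC(=O)c1cccc(Cl)c1
Why: Peracid epoxidation picks the allylsilane alkene, the most electron-rich of the four, and the acid formed opens the epoxide through the β-silyl cation with loss of silicon (desilylative epoxide opening) to give the 2-substituted allylic alcohol.

Step 15
Reactants: 23
Product: 24 (4R,6R,7S,8R)-14,15-bis(TBDPS-oxy)-6-(TES-oxy)-8,12-epoxygermacra-1(10)E,11(13)-diene (cyclodecene trans-fused to a 3-methylideneoxolane; every centre arranged as in 30)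
Conditions: Pd2(dba)3 (5 mol %), DPE-Phos (12 mol %), NaOtBu (2 equiv), toluene, 95 °C, 23 added over 10 h to a final 0.002 M
Reagents that add atoms: none
Why: Proposed new method: zerovalent palladium inserts into the C10–Br bond, the C12 alkoxide replaces bromide on palladium, the C8=C9 alkene inserts syn into the Pd–O bond and C(sp3)–C(sp2) reductive elimination joins C9 to C10, so O–C8 and C9–C10 form in one catalytic cycle. The closest known reaction type is the palladium-catalysed carboetherification of γ-hydroxy alkenes with aryl or alkenyl bromides, whose intramolecular form is known only for five- and six-membered carbocycles; a ten-membered closure is the new element. The oxolane closes in a 5-exo-trig alkoxypalladation and the carbocycle by reductive elimination from an eleven-membered alkyl(alkenyl)palladium chelate, giving the ten-membered ring with its alkene cis in the ring. C8 is set in the insertion, where the C7 substituent lies pseudo-equatorial and the oxolane forms 2,3-trans (H7 and H8 anti, C8 R), the preference known for 3-substituted pent-4-en-1-ols; the C1=C10 geometry is carried over with retention from the (Z)-bromide. The step needs cyclisation to beat oligomerisation, β-hydride elimination of the alkoxide and Heck insertion, which slow addition at high dilution, the wide-bite-angle diphosphine and the cis arrangement of C9 (as Br) and C2 on the alkene should secure.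

Step 16
Reactants: 24
Product: 25 (4R,6R,7R,8R)-14,15-bis(TBDPS-oxy)-8,12-epoxygermacra-1(10)E,11(13)-dien-6-ol
Conditions: PPTS (cat.), MeOH/CH2Cl2, 0 °C
Reagents that add atoms: none
Why: Acid-catalysed methanolysis removes the secondary TES ether much faster than the primary TBDPS ethers, and no lactone is present yet that could migrate to O6.

Step 17
Reactants: 25; 26 angelic acid, (2Z)-2-methylbut-2-enoic acid
Product: 28 (4R,6R,7S,8R)-6-angeloyloxy-14,15-bis(TBDPS-oxy)-8,12-epoxygermacra-1(10)E,11(13)-diene, via angelic trichlorobenzoic anhydride 27 (not isolated)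
Conditions: 26, 2,4,6-trichlorobenzoyl chloride, Et3N, toluene, rt; then 25, 80 °C
Reagents that add atoms: none
Why: Yamaguchi esterification via the mixed anhydride acylates the hindered C6 alcohol under conditions known to keep the (Z)-geometry of angelic acid.

Step 18
Reactants: 28
Product: 29 (4R,6R,7R,8R)-6-angeloyloxy-14,15-bis(TBDPS-oxy)germacra-1(10)E,11(13)-dien-12,8-olide
Conditions: CrO3·2pyridine (12 equiv, from CrO3 and pyridine), CH2Cl2, rt
Reagents that add atoms: chromium trioxide, O=[Cr](=O)=O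
Why: Allylic C–H oxidation by CrO3·2pyridine is fastest at C12, which is both allylic and α to the ring oxygen, and is the known way to turn 3-methylideneoxolanes into α-methylene-γ-butyrolactones.

Step 19
Reactants: 29
Product: 30 (4R,6R,7R,8R)-6-angeloyloxy-14,15-dihydroxygermacra-1(10)E,11(13)-dien-12,8-olide (CNP0147777.1)
Conditions: HF·pyridine, pyridine, THF, 0 °C to rt
Reagents that add atoms: none
Why: Fluoride-mediated desilylation with buffered HF·pyridine frees C14–OH and C15–OH without adding to the α-methylene lactone or isomerising the angelate.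

**Compound list**

1 | hex-5-ynoic acid | C#CCCCC(=O)O | starting material
2 | (4S)-4-benzyl-1,3-oxazolidin-2-one | O=C1N[C@@H](Cc2ccccc2)CO1 | starting material
3 | hex-5-ynoic pivalic anhydride | C#CCCCC(=O)OC(=O)C(C)(C)C | intermediate
4 | (4S)-4-benzyl-3-(hex-5-ynoyl)-1,3-oxazolidin-2-one | C#CCCCC(=O)N1[C@@H](Cc2ccccc2)COC1=O | intermediate
5 | sodium (Z)-enolate of 4 | [Na+].[O-]/C(=C\CCC#C)N1[C@@H](Cc2ccccc2)COC1=O | intermediate
6 | (4S)-4-benzyl-3-[(2R)-2-(prop-2-en-1-yl)hex-5-ynoyl]-1,3-oxazolidin-2-one | C#CCC[C@H](CC=C)C(=O)N1[C@@H](Cc2ccccc2)COC1=O | intermediate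
7 | (2R)-2-(prop-2-en-1-yl)hex-5-yn-1-ol | C#CCC[C@H](CC=C)CO | intermediate
8 | dilithium alkoxide–acetylide of 7 | [Li+].[Li+].[C-]#CCC[C@H](CC=C)C[O-] | intermediate
9 | (2R)-2-(prop-2-en-1-yl)hept-5-yne-1,7-diol | OCC#CCC[C@H](CC=C)CO | intermediate
10 | (2Z,6R)-6-(prop-2-en-1-yl)-2-(tributylstannyl)hept-2-ene-1,7-diol | OC/C(=C/CC[C@H](CC=C)CO)[Sn](CCCC)(CCCC)CCCC | intermediate
11 | (2Z,6R)-1,7-bis(TBDPS-oxy)-6-(prop-2-en-1-yl)-2-(tributylstannyl)hept-2-ene | CC(C)(C)[Si](c1ccccc1)(c1ccccc1)OC/C(=C/CC[C@H](CC=C)CO[Si](c1ccccc1)(c1ccccc1)C(C)(C)C)[Sn](CCCC)(CCCC)CCCC | intermediate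
12 | (2Z,6R)-2-bromo-1,7-bis(TBDPS-oxy)-6-(prop-2-en-1-yl)hept-2-ene | CC(C)(C)[Si](c1ccccc1)(c1ccccc1)OC/C(Br)=C/CC[C@H](CC=C)CO[Si](c1ccccc1)(c1ccccc1)C(C)(C)C | intermediate
13 | vicinal diol from the allyl group of 12 (both epimers at the new carbinol) | CC(C)(C)[Si](c1ccccc1)(c1ccccc1)OC/C(Br)=C/CC[C@H](CC(O)CO)CO[Si](c1ccccc1)(c1ccccc1)C(C)(C)C | intermediate
14 | (3R,6Z)-7-bromo-8-(TBDPS-oxy)-3-[(TBDPS-oxy)methyl]oct-6-enal | CC(C)(C)[Si](c1ccccc1)(c1ccccc1)OC/C(Br)=C/CC[C@H](CC=O)CO[Si](c1ccccc1)(c1ccccc1)C(C)(C)C | intermediate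
15 | (4S)-4-benzyl-3-[(2E)-but-2-enoyl]-1,3-oxazolidin-2-one | C/C=C/C(=O)N1[C@@H](Cc2ccccc2)COC1=O | intermediate
16 | dibutylboron (Z)-dienolate of 15 | CCCCB(CCCC)O/C(=C\C=C)N1[C@@H](Cc2ccccc2)COC1=O | intermediate
17 | (4S)-4-benzyl-3-[(2S,3R,5R,8Z)-9-bromo-10-(TBDPS-oxy)-5-[(TBDPS-oxy)methyl]-2-ethenyl-3-hydroxydec-8-enoyl]-1,3-oxazolidin-2-one | O=C1OC[C@H](Cc2ccccc2)N1C(=O)[C@@H](C=C)[C@H](O)C[C@H](CO[Si](c1ccccc1)(c1ccccc1)C(C)(C)C)CC/C=C(\Br)CO[Si](c1ccccc1)(c1ccccc1)C(C)(C)C | intermediate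
18 | TES ether of 17 (C6–O–SiEt3) | O=C1OC[C@H](Cc2ccccc2)N1C(=O)[C@@H](C=C)[C@H](O[Si](CC)(CC)CC)C[C@H](CO[Si](c1ccccc1)(c1ccccc1)C(C)(C)C)CC/C=C(\Br)CO[Si](c1ccccc1)(c1ccccc1)C(C)(C)C | intermediate
19 | S-ethyl (2S,3R,5R,8Z)-9-bromo-10-(TBDPS-oxy)-5-[(TBDPS-oxy)methyl]-2-ethenyl-3-(TES-oxy)dec-8-enethioate | CCSC(=O)[C@@H](C=C)[C@H](O[Si](CC)(CC)CC)C[C@H](CO[Si](c1ccccc1)(c1ccccc1)C(C)(C)C)CC/C=C(\Br)CO[Si](c1ccccc1)(c1ccccc1)C(C)(C)C | intermediate
20 | tertiary carbinol from 19 carrying two CH2SiMe3 groups on C11 | C[Si](C)(C)CC(O)(C[Si](C)(C)C)[C@@H](C=C)[C@H](O[Si](CC)(CC)CC)C[C@H](CO[Si](c1ccccc1)(c1ccccc1)C(C)(C)C)CC/C=C(\Br)CO[Si](c1ccccc1)(c1ccccc1)C(C)(C)C | intermediate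
21 | [(3R,4R,6R,9Z)-10-bromo-11-(TBDPS-oxy)-6-[(TBDPS-oxy)methyl]-3-ethenyl-2-methylidene-4-(TES-oxy)undec-9-en-1-yl]trimethylsilane | C=C(C[Si](C)(C)C)[C@@H](C=C)[C@H](O[Si](CC)(CC)CC)C[C@H](CO[Si](c1ccccc1)(c1ccccc1)C(C)(C)C)CC/C=C(\Br)CO[Si](c1ccccc1)(c1ccccc1)C(C)(C)C | intermediate
22 | epoxide of the allylsilane alkene of 21 (both epimers at C11) | C[Si](C)(C)CC1(CO1)[C@@H](C=C)[C@H](O[Si](CC)(CC)CC)C[C@H](CO[Si](c1ccccc1)(c1ccccc1)C(C)(C)C)CC/C=C(\Br)CO[Si](c1ccccc1)(c1ccccc1)C(C)(C)C | intermediate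
23 | (3R,4R,6R,9Z)-10-bromo-11-(TBDPS-oxy)-6-[(TBDPS-oxy)methyl]-3-ethenyl-2-methylidene-4-(TES-oxy)undec-9-en-1-ol | OCC(=C)[C@@H](C=C)[C@H](O[Si](CC)(CC)CC)C[C@H](CO[Si](c1ccccc1)(c1ccccc1)C(C)(C)C)CC/C=C(\Br)CO[Si](c1ccccc1)(c1ccccc1)C(C)(C)C | intermediate
24 | (4R,6R,7S,8R)-14,15-bis(TBDPS-oxy)-6-(TES-oxy)-8,12-epoxygermacra-1(10)E,11(13)-diene | C=C1CO[C@@H]2C/C(CO[Si](c3ccccc3)(c3ccccc3)C(C)(C)C)=C\CC[C@@H](CO[Si](c3ccccc3)(c3ccccc3)C(C)(C)C)C[C@@H](O[Si](CC)(CC)CC)[C@@H]12 | intermediate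
25 | (4R,6R,7R,8R)-14,15-bis(TBDPS-oxy)-8,12-epoxygermacra-1(10)E,11(13)-dien-6-ol | C=C1CO[C@@H]2C/C(CO[Si](c3ccccc3)(c3ccccc3)C(C)(C)C)=C\CC[C@@H](CO[Si](c3ccccc3)(c3ccccc3)C(C)(C)C)C[C@@H](O)[C@@H]12 | intermediate
26 | angelic acid, (2Z)-2-methylbut-2-enoic acid | C/C=C(/C)C(=O)O | starting material
27 | angelic 2,4,6-trichlorobenzoic anhydride | C/C=C(/C)C(=O)OC(=O)c1c(Cl)cc(Cl)cc1Cl | intermediate
28 | (4R,6R,7S,8R)-6-angeloyloxy-14,15-bis(TBDPS-oxy)-8,12-epoxygermacra-1(10)E,11(13)-diene | C=C1CO[C@@H]2C/C(CO[Si](c3ccccc3)(c3ccccc3)C(C)(C)C)=C\CC[C@@H](CO[Si](c3ccccc3)(c3ccccc3)C(C)(C)C)C[C@@H](OC(=O)/C(C)=C\C)[C@@H]12 | intermediate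
29 | (4R,6R,7R,8R)-6-angeloyloxy-14,15-bis(TBDPS-oxy)germacra-1(10)E,11(13)-dien-12,8-olide | C=C1C(=O)O[C@@H]2C/C(CO[Si](c3ccccc3)(c3ccccc3)C(C)(C)C)=C\CC[C@@H](CO[Si](c3ccccc3)(c3ccccc3)C(C)(C)C)C[C@@H](OC(=O)/C(C)=C\C)[C@@H]12 | intermediate
30 | (4R,6R,7R,8R)-6-angeloyloxy-14,15-dihydroxygermacra-1(10)E,11(13)-dien-12,8-olide (CNP0147777.1) | C=C1C(=O)O[C@@H]2C/C(CO)=C\CC[C@@H](CO)C[C@@H](OC(=O)/C(C)=C\C)[C@@H]12 | target

**Count and risks**

Total steps: 19. Longest linear sequence: 18 (steps 1–8 and 10–19; step 9 is a one-step side branch).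

Steps most likely to fail:

Step 15 (Proposed new method). Closure of the ten-membered ring may lose to oligomerisation, to β-hydride elimination from the palladium alkoxide (oxidation of the allylic alcohol, reduction of the bromide) or to Heck-type insertion. The fallback keeps the same ring-closing bond but builds it in known stages. It sets out from 23: iodoetherification (I2, NaHCO3, MeCN, 0 °C) should give the 2,3-trans 2-(iodomethyl)-4-methylideneoxolane F1; a silver-assisted Kornblum oxidation (AgBF4, DMSO; then Et3N) the oxolane-2-carbaldehyde F2; an intramolecular Nozaki–Hiyama–Kishi reaction (CrCl2, NiCl2 cat., DMSO, high dilution) closes the ring between C9 and C10 to the C9 allylic alcohol F3; methyl chloroformate and pyridine give the C9 methyl carbonate F4; palladium-catalysed formate hydrogenolysis (Pd(OAc)2, PBu3, HCO2H, Et3N), with hydride delivered to the more hindered allyl terminus C9, removes the extra oxygen and comes back to the route at 24.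

Step 18. The C–H oxidation may be unselective, attacking the other allylic methylenes (C9, C2) or the silyloxymethyl C14 instead of C12, or may stall. The fallback splits the oxidation into two milder events: from 28, hydride abstraction at C12 with DDQ in CH2Cl2/pH 7 buffer and capture by water should give the C12 lactol F5, and MnO2 in CH2Cl2 oxidises this allylic lactol, returning to the route at 29.

Step 14. The epoxidation may lose chemoselectivity (vinyl group or bromoalkene reacting), or the acid released may cleave the TES ether during the desilylative opening. The fallback replaces oxygen transfer by halodesilylation and substitution: from 21, N-bromosuccinimide (CH2Cl2, −78 °C) gives, by electrophilic attack with allylic transposition and loss of silicon, the allylic bromide F6; CsOAc in DMF gives the allylic acetate F7; K2CO3 in MeOH returns to the route at 23.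

**Further compounds**

F1 | step 15 | 2-(iodomethyl)-4-methylideneoxolane from 23 (O–C8 closed, C9–I, acyclic C9/C10) | C=C1CO[C@H](CI)[C@H]1[C@H](O[Si](CC)(CC)CC)C[C@H](CO[Si](c2ccccc2)(c2ccccc2)C(C)(C)C)CC/C=C(\Br)CO[Si](c2ccccc2)(c2ccccc2)C(C)(C)C
F2 | step 15 | oxolane-2-carbaldehyde (C9 aldehyde) | C=C1CO[C@H](C=O)[C@H]1[C@H](O[Si](CC)(CC)CC)C[C@H](CO[Si](c2ccccc2)(c2ccccc2)C(C)(C)C)CC/C=C(\Br)CO[Si](c2ccccc2)(c2ccccc2)C(C)(C)C
F3 | step 15 | 9-hydroxy derivative of 24 (both C9 epimers) | C=C1CO[C@@H]2C(O)/C(CO[Si](c3ccccc3)(c3ccccc3)C(C)(C)C)=C\CC[C@@H](CO[Si](c3ccccc3)(c3ccccc3)C(C)(C)C)C[C@@H](O[Si](CC)(CC)CC)[C@@H]12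
F4 | step 15 | C9 methyl carbonate of F3 | C=C1CO[C@@H]2C(OC(=O)OC)/C(CO[Si](c3ccccc3)(c3ccccc3)C(C)(C)C)=C\CC[C@@H](CO[Si](c3ccccc3)(c3ccccc3)C(C)(C)C)C[C@@H](O[Si](CC)(CC)CC)[C@@H]12
F5 | step 18 | C12 lactol of 28 (both C12 epimers) | C=C1C(O)O[C@@H]2C/C(CO[Si](c3ccccc3)(c3ccccc3)C(C)(C)C)=C\CC[C@@H](CO[Si](c3ccccc3)(c3ccccc3)C(C)(C)C)C[C@@H](OC(=O)/C(C)=C\C)[C@@H]12
F6 | step 14 | allylic bromide corresponding to 23 (CH2Br in place of CH2OH) | BrCC(=C)[C@@H](C=C)[C@H](O[Si](CC)(CC)CC)C[C@H](CO[Si](c1ccccc1)(c1ccccc1)C(C)(C)C)CC/C=C(\Br)CO[Si](c1ccccc1)(c1ccccc1)C(C)(C)C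
F7 | step 14 | acetate of 23 | CC(=O)OCC(=C)[C@@H](C=C)[C@H](O[Si](CC)(CC)CC)C[C@H](CO[Si](c1ccccc1)(c1ccccc1)C(C)(C)C)CC/C=C(\Br)CO[Si](c1ccccc1)(c1ccccc1)C(C)(C)C
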